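(Readings and results are calculated from invented constants; noise was put on by code.)

| flask | substrate | capture agent | gas | free catalyst | second catalyst | remark | time |
|---|---|---|---|---|---|---|---|
| alpha | 0.12 M | 1.3 mM | 41 mM (held) | 0.25 mM | 17 mM | run made earlier |  |
| delta | 0.12 M | 4.7 mM | 41 mM (held) | 0.25 mM | 17 mM | run made earlier |  |
| amber | 0.12 M | 1.50 mM | 41 mM (held) | 0.25 mM | 17 mM |  | 8.0 d |
| red | 0.12 M | 3.00 mM | 41 mM (held) | 0.25 mM | 17 mM |  | 8.0 d |
| teal | 0.12 M | 6.00 mM | 41 mM (held) | 0.25 mM | 17 mM |  | 8.0 d |

| run | time / d | product / % | substrate / % |
|---|---|---|---|
| alpha | 2.08 | 53.9 | 18.6 |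
| alpha | 4.00 | 85.4 | 3.1 |
| alpha | 6.00 | 95.7 | 0.9 |
| alpha | 8.00 | 98.0 | 0 |
| delta | 1.04 | 21.6 | 43.2 |
| delta | 3.00 | 70.5 | 9.1 |
| delta | 5.00 | 89.5 | 1.8 |
| delta | 8.00 | 95.8 | 0.4 |

(standard deviation of a reading: 0.3 percentage points)

* amount of product at the end, in percent of the substrate charged for amber, red, teal, in this order
* the shape of the row from first to last (hardly changes / falls all the way / falls, then rises / rises all the way / rises, then falls)

- the numbers in the tables scatter with a standard deviation of 0.3 percentage points
- at the start none of the gas is in solution
- "hardly changes" means that all values lie within two and a half points (for a concentration: within two and a half percent of the largest)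

**Reading time.** At 8.0 d, the time of reading, the alpha flask shows 0% substrate and the delta flask 0.4%, each close to zero given a scatter of 0.3 percentage points. So I read the end product as a balance of where the substrate went, not as a rate.

**First extreme.** Suppose the capture agent takes nothing. Product then does not depend on its charge, the row is flat, and alpha and delta read alike. But their end products differ by 2.2 points, which is more than the scatter of one reading.

**Second extreme.** Suppose instead that each capture agent removes one substrate equivalent for good. In each flask its charge is smaller than that of substrate, so on this supposition it is the limiting reagent of this side path. A flask then gives up [capture agent] over [substrate], as charged, which is 5.00% for teal; I call this share the toll.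

**Between them.** From alpha to delta the toll grows by 2.8 points, and the observed gap falls short of that by 0.63 points. This is about twice the scatter of one reading, and the gap is a difference of two readings, so I commit to the full toll.

**Zero point.** Adding its toll back to each end product gives 99.1% for alpha and 99.7% for delta. Their mean, 99.4%, is the zero of my scale. Subtracting the tolls, I expect 98.2% for amber, 96.9% for red and 94.4% for teal.

**The forecast.** The forecast gives 97.9%, 96.9% and 95%, a row that falls all the way, on the ground of a “near-stoichiometric, permanent loss”, and for amber and teal I hold to my 98.2% and 94.4%.

**The flasks.** Amber, red and teal give 98.0%, 96.8% and 94.3%, a row that falls all the way.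

    substrate + free catalyst → free catalyst + open intermediate (k = 0.0371 /M/s)
    coupling partner + second catalyst + open intermediate → second catalyst + product (k = 0.0161 /M²/s)
    open intermediate + capture agent → trapped intermediate (k = 0.00122 /M/s)
    gas ⇌ coupling partner, rate k4*(csat - [coupling partner]) (kL = 5.22 × 10⁻⁴ /s)

**Toll again.** At 8.00 d teal holds 5.00% as trapped intermediate, with 0% of its capture agent left unbound, and its toll is 5.00%. Scaled to the charge of red, the toll is 2.50%, and at 8.00 d red holds 2.50% as trapped intermediate.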